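**Retrosynthetic overview**

1. The last step only unmasks the phenol; the TBS-protected dienone is cut at C1–C2 and C3–C4 into pent-1-en-4-yne (C2, C3 and the allyl group) and a 3,4-dimethoxy-4-alkylcyclobut-2-enone (C4, C5, C6, C1).
2. Forward, zerovalent nickel inserts the alkyne into the strained acyl–C4 bond of the cyclobutenone: a strain-release formal [4+2] that makes both bonds and delivers the dienone at its final oxidation level.
3. Enabling feature: ring atoms C1(=O)–C6H=C5(OMe)–C4(OMe)(alkyl) are a squarate-type cyclobutenone in disguise, and C4 is quaternary, so the annulation product cannot tautomerise to a phenol and stays a cyclohexa-2,5-dienone.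
4. The cyclobutenone comes from methyl semisquarate (from dimethyl squarate) by 1,2-addition of an (R)-configured secondary alkyllithium and O-methylation. The side-chain centre derives from (S)-propylene oxide (epoxide opening, iodide with inversion, retentive exchange and addition). C4 is set in the addition, with only modest substrate control and removal of the unwanted epimer, and is carried through the annulation with retention.
5. Ring order: the arene and the four-membered ring are bought; the six-membered dienone ring is the only ring made, in the penultimate step.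

Key step: step 7

Assumption: the target is read as (4R) at the ring carbon and (2R) at the side-chain methine; the ring is numbered C1 (C=O) to C6 and the side-chain methine is called C2′.

**Route**

Step 1
Reactants: 1 4-bromo-2-methoxyphenol
Product: 2 (4-bromo-2-methoxyphenoxy)(tert-butyl)dimethylsilane
Conditions: TBSCl, imidazole, DMF, rt
Reagents that add atoms: tert-butyldimethylsilyl chloride (TBSCl), CC(C)(C)[Si](C)(C)Cl
Why: Imidazole-promoted silyl ether formation masks the acidic phenol for the organometallic steps; no stereocentre is involved.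

Step 2
Reactants: 2 (4-bromo-2-methoxyphenoxy)(tert-butyl)dimethylsilane; 3 (2S)-2-methyloxirane
Product: 5 (2S)-1-{4-[(tert-butyldimethylsilyl)oxy]-3-methoxyphenyl}propan-2-ol, via arylmagnesium bromide 4 (not isolated)
Conditions: Mg, THF, 40 °C; then CuBr·SMe2 (10 mol%), 3, −30 to 0 °C; aq. NH4Cl
Reagents that add atoms: none
Why: Copper-catalysed SN2 opening of the terminal epoxide by the aryl Grignard reagent occurs at the unsubstituted CH2, so the (S) carbinol centre of 3 is carried over untouched.

Step 3
Reactants: 5 (2S)-1-{4-[(tert-butyldimethylsilyl)oxy]-3-methoxyphenyl}propan-2-ol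
Product: 6 tert-butyl{4-[(2R)-2-iodopropyl]-2-methoxyphenoxy}dimethylsilane
Conditions: PPh3, I2, N-methylimidazole, CH2Cl2, −10 °C
Reagents that add atoms: iodine, II
Why: Appel iodination, in which iodide displaces the alkoxyphosphonium group by SN2 with inversion, should turn the (S) alcohol into the (R) iodide, the low temperature limiting iodide–iodide exchange.

Step 4
Reactants: 7 3,4-dimethoxycyclobut-3-ene-1,2-dione (dimethyl squarate)
Product: 9 3-methoxycyclobut-3-ene-1,2-dione (methyl semisquarate), via 4-hydroxy-2,3-dimethoxycyclobut-2-en-1-one 8 (not isolated)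
Conditions: LiAlH(O-t-Bu)3, THF, −78 to −20 °C; then conc. HCl, CH2Cl2, rt
Reagents that add atoms: none
Why: Partial reduction with the hindered hydride should stop at the hydroxycyclobutenone, and acid then expels methanol with allylic transposition to the semisquarate, the established way to alkyl semisquarates.

Step 5
Reactants: 6 tert-butyl{4-[(2R)-2-iodopropyl]-2-methoxyphenoxy}dimethylsilane; 9 3-methoxycyclobut-3-ene-1,2-dione
Product: 11 (4S)-4-[(2R)-1-{4-[(tert-butyldimethylsilyl)oxy]-3-methoxyphenyl}propan-2-yl]-4-hydroxy-3-methoxycyclobut-2-en-1-one, via secondary alkyllithium 10 (not isolated)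
Conditions: t-BuLi (2.1 equiv), pentane/Et2O 3:2, −100 °C (6 added to t-BuLi), few min; then 9 in Et2O, −100 to −78 °C; aq. NH4Cl at −78 °C; chromatographic removal of the C4 epimer
Reagents that add atoms: none
Why: Iodine–lithium exchange at −100 °C and the 1,2-addition of the secondary alkyllithium both proceed with retention, so C2′ should be (R); the addition takes the ketone-like carbonyl next to C–OMe (the other is a vinylogous ester); C4 forms under modest substrate control only (lithium-bridged open transition state with C2′–H over the ring and the CH2Ar arm away from the methoxy-bearing flank, which points to 4S), so the (4R) epimer is removed here.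

Step 6
Reactants: 11 (4S)-4-[(2R)-1-{4-[(tert-butyldimethylsilyl)oxy]-3-methoxyphenyl}propan-2-yl]-4-hydroxy-3-methoxycyclobut-2-en-1-one
Product: 12 (4S)-4-[(2R)-1-{4-[(tert-butyldimethylsilyl)oxy]-3-methoxyphenyl}propan-2-yl]-3,4-dimethoxycyclobut-2-en-1-one
Conditions: MeI, Ag2O, 4 Å MS, MeCN, rt, dark
Reagents that add atoms: methyl iodide (MeI), CI
Why: Purdie methylation of the tertiary alcohol under non-basic conditions should avoid cleavage of the hydroxycyclobutenone ring and touches no stereocentre.

Step 7
Reactants: 12 (4S)-4-[(2R)-1-{4-[(tert-butyldimethylsilyl)oxy]-3-methoxyphenyl}propan-2-yl]-3,4-dimethoxycyclobut-2-en-1-one; 13 pent-1-en-4-yne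
Product: 14 (4R)-4-[(2R)-1-{4-[(tert-butyldimethylsilyl)oxy]-3-methoxyphenyl}propan-2-yl]-4,5-dimethoxy-2-(prop-2-en-1-yl)cyclohexa-2,5-dien-1-one
Conditions: Ni(cod)2 (15 mol%), THF, 0 °C to rt, 13 (3 equiv) added slowly
Reagents that add atoms: none
Why: Proposed new method: zerovalent nickel adds oxidatively into the strained acyl–C4 bond of 12 to give a nickelacyclopentenone (equally an η4-vinylketene complex), the alkyne of 13 inserts, and C–C reductive elimination from the seven-membered nickelacycle releases 14 and the catalyst, so that C1–C2 and C3–C4 form in one operation with relief of the four-ring strain. The closest known reaction type is the Ni(cod)2-catalysed [4+2] benzannulation of cyclobutenones with alkynes to phenols; new here is a 4,4-disubstituted 4-alkoxycyclobutenone, whose product cannot tautomerise and so stays at the cyclohexa-2,5-dienone stage, combined with a terminal alkyne. The six-membered ring is closed by the final C(sp2)–C(sp2) reductive elimination of this formal [4+2] annulation (four carbons from 12, two from 13). No new stereocentre is formed: C4 passes from the acyl carbon to nickel and from nickel to the alkyne carbon on the same face (retention), and the low temperature keeps the uncatalysed ring opening to a free, planar vinylketene, which would scramble C4, out of play. The step needs regioselectivity (allyl-bearing carbon to C1, CH to C4) and chemoselectivity for the alkyne over the alkene of 13: the fully substituted C4 can bond without severe strain only to the unsubstituted alkyne terminus, and under phosphine-free conditions the pendant allyl alkene can chelate nickel sitting on that terminal carbon, which steers the acyl carbon to the allyl-bearing carbon, while the alkene itself is a far poorer insertion partner than the alkyne.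

Step 8
Reactants: 14 (4R)-4-[(2R)-1-{4-[(tert-butyldimethylsilyl)oxy]-3-methoxyphenyl}propan-2-yl]-4,5-dimethoxy-2-(prop-2-en-1-yl)cyclohexa-2,5-dien-1-one
Product: 15 (4R)-4-[(2R)-1-(4-hydroxy-3-methoxyphenyl)propan-2-yl]-4,5-dimethoxy-2-(prop-2-en-1-yl)cyclohexa-2,5-dien-1-one
Conditions: TBAF, AcOH, THF, 0 °C
Reagents that add atoms: none
Why: Fluoride-mediated cleavage of the aryl silyl ether, buffered with acetic acid so that the phenoxide does not attack the quinol ether dienone, should free the phenol without touching either stereocentre.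

**Compound list**

1 | 4-bromo-2-methoxyphenol | COc1cc(Br)ccc1O | starting material
2 | (4-bromo-2-methoxyphenoxy)(tert-butyl)dimethylsilane | COc1cc(Br)ccc1O[Si](C)(C)C(C)(C)C | intermediate
3 | (2S)-2-methyloxirane ((S)-propylene oxide) | C[C@H]1CO1 | starting material
4 | {4-[(tert-butyldimethylsilyl)oxy]-3-methoxyphenyl}magnesium bromide (formed in the flask) | COc1cc([Mg]Br)ccc1O[Si](C)(C)C(C)(C)C | intermediate
5 | (2S)-1-{4-[(tert-butyldimethylsilyl)oxy]-3-methoxyphenyl}propan-2-ol | C[C@H](O)Cc1ccc(O[Si](C)(C)C(C)(C)C)c(OC)c1 | intermediate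
6 | tert-butyl{4-[(2R)-2-iodopropyl]-2-methoxyphenoxy}dimethylsilane | C[C@@H](I)Cc1ccc(O[Si](C)(C)C(C)(C)C)c(OC)c1 | intermediate
7 | 3,4-dimethoxycyclobut-3-ene-1,2-dione (dimethyl squarate) | COC1=C(OC)C(=O)C1=O | starting material
8 | 4-hydroxy-2,3-dimethoxycyclobut-2-en-1-one (racemic, formed in the flask) | COC1=C(OC)C(O)C1=O | intermediate
9 | 3-methoxycyclobut-3-ene-1,2-dione (methyl semisquarate) | COC1=CC(=O)C1=O | intermediate
10 | [(2R)-1-{4-[(tert-butyldimethylsilyl)oxy]-3-methoxyphenyl}propan-2-yl]lithium (formed in the flask) | C[C@@H]([Li])Cc1ccc(O[Si](C)(C)C(C)(C)C)c(OC)c1 | intermediate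
11 | (4S)-4-[(2R)-1-{4-[(tert-butyldimethylsilyl)oxy]-3-methoxyphenyl}propan-2-yl]-4-hydroxy-3-methoxycyclobut-2-en-1-one | O=C1C=C(OC)[C@@]1(O)[C@H](C)Cc2ccc(O[Si](C)(C)C(C)(C)C)c(OC)c2 | intermediate
12 | (4S)-4-[(2R)-1-{4-[(tert-butyldimethylsilyl)oxy]-3-methoxyphenyl}propan-2-yl]-3,4-dimethoxycyclobut-2-en-1-one | O=C1C=C(OC)[C@@]1(OC)[C@H](C)Cc2ccc(O[Si](C)(C)C(C)(C)C)c(OC)c2 | intermediate
13 | pent-1-en-4-yne | C=CCC#C | starting material
14 | (4R)-4-[(2R)-1-{4-[(tert-butyldimethylsilyl)oxy]-3-methoxyphenyl}propan-2-yl]-4,5-dimethoxy-2-(prop-2-en-1-yl)cyclohexa-2,5-dien-1-one | C=CCC1=C[C@](OC)([C@H](C)Cc2ccc(O[Si](C)(C)C(C)(C)C)c(OC)c2)C(OC)=CC1=O | intermediate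
15 | (4R)-4-[(2R)-1-(4-hydroxy-3-methoxyphenyl)propan-2-yl]-4,5-dimethoxy-2-(prop-2-en-1-yl)cyclohexa-2,5-dien-1-one | C=CCC1=C[C@](OC)([C@H](C)Cc2ccc(O)c(OC)c2)C(OC)=CC1=O | target

**Step count and risks**

Total step count: 8. Longest linear sequence: 7 steps (1, 2, 3, 5, 6, 7, 8); step 4 is a one-step branch.

Steps most likely to fail:

1. Step 7 (Proposed new method). What may go wrong: insertion of the alkyne in the opposite orientation, nickel-induced oligomerisation of the terminal alkyne ahead of productive insertion, and leakage of the C4 configuration through a free vinylketene. The fallback uses known chemistry, sets out from iodide 6 (via alkyllithium 10) and comes back at 14. Commercial 3-methoxyphenol is O-allylated (allyl bromide, K2CO3, acetone) to 1-methoxy-3-(prop-2-en-1-yloxy)benzene F1. Aromatic Claisen rearrangement (N,N-diethylaniline, reflux) gives 2-allyl-5-methoxyphenol F2 after removal of the other ortho isomer. Oxidation with potassium nitrosodisulfonate (aq. KH2PO4, acetone) gives 2-allyl-5-methoxy-1,4-benzoquinone F3. Alkyllithium 10 then adds 1,2 to the C4 carbonyl of F3, the one that is not a vinylogous ester, at −100 to −78 °C (aq. NH4Cl quench) to give (4R)-4-[(2R)-1-{4-[(tert-butyldimethylsilyl)oxy]-3-methoxyphenyl}propan-2-yl]-4-hydroxy-5-methoxy-2-(prop-2-en-1-yl)cyclohexa-2,5-dien-1-one F4 after separation from its C4 epimer. Purdie methylation (MeI, Ag2O) of F4 gives 14. In this fallback C4 is formed without control and rests on the epimer separation.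

2. Step 5. What may go wrong: loss of configuration of the secondary alkyllithium before capture (radical pathways during the exchange, local warming), competing conjugate addition, and weak facial discrimination at C4. The fallback sets out from arylmagnesium bromide 4 (from 2) and comes back at 12. Copper-catalysed coupling of 4 with 2,3-dibromopropene gives tert-butyl[4-(2-bromoprop-2-en-1-yl)-2-methoxyphenoxy]dimethylsilane F5. Bromine–lithium exchange (t-BuLi, −78 °C) gives the alkenyllithium F6, which has no stereocentre to lose and adds to 9 to give racemic 4-hydroxy-3-methoxy-4-(3-arylprop-1-en-2-yl)cyclobut-2-en-1-one F7. Purdie methylation gives the 3,4-dimethoxy analogue F8. Asymmetric hydrogenation of the 1,1-disubstituted alkene of F8 with [Ir(cod)(t-Bu-PHOX)][B(3,5-(CF3)2C6H3)4] under H2 (ligand antipode chosen for the (R) centre) sets C2′ under catalyst control and gives 12 together with its C4 epimer, which is separated. This secures C2′ but does not improve the C4 selectivity.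

3. Step 3. What may go wrong: erosion of enantiopurity by iodide–iodide exchange at the secondary iodide and elimination to the propenyl arene. The fallback sets out from arylmagnesium bromide 4 and comes back at 6. Reaction of 4 with 2-(iodomethyl)-4,4,5,5-tetramethyl-1,3,2-dioxaborolane (ate complex, then 1,2-metallate shift) gives the benzylic boronic ester 2-{4-[(tert-butyldimethylsilyl)oxy]-3-methoxybenzyl}-4,4,5,5-tetramethyl-1,3,2-dioxaborolane F9. Lithiation–borylation with lithiated ethyl N,N-diisopropylcarbamate (s-BuLi with the sparteine antipode chosen for the (S) product, Et2O, −78 °C, then warming) gives the secondary boronic ester 2-[(2S)-1-{4-[(tert-butyldimethylsilyl)oxy]-3-methoxyphenyl}propan-2-yl]-4,4,5,5-tetramethyl-1,3,2-dioxaborolane F10. Its boronate complex with 3,5-bis(trifluoromethyl)phenyllithium reacts with I2 with inversion to give 6.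

**Further compounds**

F1 | step 7 | 1-methoxy-3-(prop-2-en-1-yloxy)benzene | C=CCOc1cccc(OC)c1
F2 | step 7 | 2-allyl-5-methoxyphenol | C=CCc1ccc(OC)cc1O
F3 | step 7 | 2-allyl-5-methoxy-1,4-benzoquinone | C=CCC1=CC(=O)C(OC)=CC1=O
F4 | step 7 | (4R)-4-[(2R)-1-{4-[(tert-butyldimethylsilyl)oxy]-3-methoxyphenyl}propan-2-yl]-4-hydroxy-5-methoxy-2-(prop-2-en-1-yl)cyclohexa-2,5-dien-1-one | C=CCC1=C[C@](O)([C@H](C)Cc2ccc(O[Si](C)(C)C(C)(C)C)c(OC)c2)C(OC)=CC1=O
F5 | step 5 | tert-butyl[4-(2-bromoprop-2-en-1-yl)-2-methoxyphenoxy]dimethylsilane | C=C(Br)Cc1ccc(O[Si](C)(C)C(C)(C)C)c(OC)c1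
F6 | step 5 | (3-{4-[(tert-butyldimethylsilyl)oxy]-3-methoxyphenyl}prop-1-en-2-yl)lithium | C=C([Li])Cc1ccc(O[Si](C)(C)C(C)(C)C)c(OC)c1
F7 | step 5 | 4-(3-{4-[(tert-butyldimethylsilyl)oxy]-3-methoxyphenyl}prop-1-en-2-yl)-4-hydroxy-3-methoxycyclobut-2-en-1-one (racemic) | O=C1C=C(OC)C1(O)C(=C)Cc2ccc(O[Si](C)(C)C(C)(C)C)c(OC)c2
F8 | step 5 | 4-(3-{4-[(tert-butyldimethylsilyl)oxy]-3-methoxyphenyl}prop-1-en-2-yl)-3,4-dimethoxycyclobut-2-en-1-one (racemic) | O=C1C=C(OC)C1(OC)C(=C)Cc2ccc(O[Si](C)(C)C(C)(C)C)c(OC)c2
F9 | step 3 | 2-{4-[(tert-butyldimethylsilyl)oxy]-3-methoxybenzyl}-4,4,5,5-tetramethyl-1,3,2-dioxaborolane | CC1(C)OB(Cc2ccc(O[Si](C)(C)C(C)(C)C)c(OC)c2)OC1(C)C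
F10 | step 3 | 2-[(2S)-1-{4-[(tert-butyldimethylsilyl)oxy]-3-methoxyphenyl}propan-2-yl]-4,4,5,5-tetramethyl-1,3,2-dioxaborolane | C[C@H](B1OC(C)(C)C(C)(C)O1)Cc2ccc(O[Si](C)(C)C(C)(C)C)c(OC)c2
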